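The numbers in the tables were computed for an exercise; the scatter is artificial.

Start from the leftover: 82.4% of Friday's charge stands neither as target nor as starting material at 10.0 h. So decide whether the next flask earns more solid substrate.

| flask | solid substrate | remark | time |
|---|---|---|---|
| Sunday's | 0.025 M | run made earlier |  |
| Friday's | 0.10 M | run made earlier |  |
| flask | 0.050 M |  | 10 h |

| run | time / h | target / % | starting material / % |
|---|---|---|---|
| Sunday's | 0.833 | 6.6 | 5.2 |
| Sunday's | 1.33 | 11.1 | 7.4 |
| Sunday's | 2.00 | 16.4 | 6.4 |
| Sunday's | 4.00 | 25.9 | 12.5 |
| Sunday's | 6.00 | 34.8 | 16.9 |
| Sunday's | 10.0 | 42.1 | 18.2 |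
| Friday's | 1.50 | 1.1 | 0.9 |
| Friday's | 3.00 | 6.1 | 0.7 |
| Friday's | 5.00 | 7.1 | 4.2 |
| Friday's | 6.00 | 9.8 | 4.0 |
| Friday's | 8.00 | 11.4 | 4.6 |
| Friday's | 10.0 | 12.7 | 4.9 |

(standard deviation of a reading: 1 percentage point)

- given per volume of solution although it is solid: solid substrate
- at the start none of the solid substrate is in solution
- starting material is what solid substrate becomes in solution
- starting material means what is dissolved; the solid is not counted in it

- alder: doubling the dissolution coefficient of the solid substrate, all else as stated
- cedar: doubling the solubility of the solid substrate, all else as stated

* the target standing at 10 h, as a percentage of the solid substrate charged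
* concentration of starting material in solution at 5.0 h, in percent of saturation
* the change that raises the amount of target at 10 h, in percent of the solid substrate charged most ("none" if none brings more than 2 percentage points) (alder / cedar / none)
* amount of target at 10 h, in percent of the solid substrate charged, after cedar

Set the zero of the scale first: a series in which the percentage stays put as the charge grows, so that the molar amount of target grows in step with the charge. Now reckon the real amount. Multiply percentage by charge to get c(target) at 10 h: 10.5 mM on Sunday, 12.7 mM on Friday. Friday's charge is 4.00 times Sunday's, yet its c(target) is 1.21 times Sunday's, so the series runs nearly zero order in the charge. The flask's charge lies at the geometric middle of the two, so take their geometric mean, 11.6 mM, as its output, the c(target) that a run of this length delivers, percentage times charge. Divide by 0.050 M: my reckoning gives 23.1%. Keep the charge at 0.050 M, since Friday's extra solid substrate bought little.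

The forecast stands slightly higher, at 23.5% (21% to 26%), with 65% of saturation at 5.0 h, cedar as the best change and 43% after cedar, on the ground that “the solid stays in excess and dissolution sets the supply”.

The flask gives 26.2%, with 18.2% of saturation at 5.0 h. The best change is alder, worth 17 percentage points against 15 points for cedar, and cedar brings 41.4%.

    starting material ⇌ target (K = 2.13, k = 0.00218 /s)
    starting material ⇌ isomer of the product A (K = 0.990, k = 9.29 × 10⁻⁵ /s)
    starting material ⇌ isomer of the product B (K = 1.40, k = 9.31 × 10⁻⁵ /s)
    solid substrate ⇌ starting material, rate k4*(cs4 - [starting material]) while solid is left; crystals form when [starting material] > cs4 (solubility = 21.0 mM, k = 4.83 × 10⁻⁵ /s)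

The flask's output is 13.1 mM. The neighbour flask at 0.20 M gives 6.56%, an output of 13.1 mM, level with it on 4.00 times the charge. The backward run from target to starting material is the main reason the flask's target stands this low: the same flask without that backward run gives 68.6% against 26.2%. In the neighbour flask, 84.9% of the charge still lies as solid substrate at 10.0 h.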